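**Strategy.** The route rests on disconnecting the acyloin bond C3(OH)–C4(=O) of the pyranone ring C. The key step is a carbene-catalysed intramolecular crossed benzoin reaction: the ring A aldehyde carbon (C4) attacks a C3 keto group. In one operation this closes ring C, installs the C4 ketone and the C3 carbinol, and fixes the labile C2 centre by dynamic kinetic resolution. The precursor is a racemic aryl ether in which O1 already joins ring A (bearing the C4 aldehyde) to C2, while C3 is the keto group of a tert-butyl α-keto ester. This ester is a temporary activating group, lost by decarboxylation in the final acid deprotection, which resets C3 trans.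

Key step: step 6

Remark: (E)-geranylboronic acid pinacol ester and tert-butyl dichloroacetate are taken as catalogue compounds; the triazolium enantiomer named in step 6 is assigned by analogy, and its equally available antipode would be used if the opposite C2 series should result.

In the names below, geranyl = (2E)-3,7-dimethylocta-2,6-dien-1-yl.

Step 1
Reactants: 1 2,4,6-trihydroxybenzaldehyde
Product: 2 2-hydroxy-4,6-bis(methoxymethoxy)benzaldehyde
Conditions: MOMCl (2.1 equiv), i-Pr2NEt (2.5 equiv), CH2Cl2, 0 °C to rt
Reagents that add atoms: chloromethyl methyl ether (MOMCl), COCCl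
Why: Williamson-type O-alkylation (acetal formation) that should stop at the bis-ether, because the last ortho hydroxyl is held in a hydrogen bond to the aldehyde and is the least nucleophilic.

Step 2
Reactants: 3 3-bromo-4,5-dihydroxybenzaldehyde
Product: 4 3-bromo-4,5-bis(methoxymethoxy)benzaldehyde
Conditions: MOMCl (2.5 equiv), i-Pr2NEt (3 equiv), CH2Cl2, 0 °C to rt
Reagents that add atoms: chloromethyl methyl ether (MOMCl), COCCl
Why: Williamson-type O-alkylation of both catechol hydroxyls, giving base-stable acetals that survive every later step up to the final acidolysis.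

Step 3
Reactants: 4 3-bromo-4,5-bis(methoxymethoxy)benzaldehyde; 5 (E)-geranylboronic acid pinacol ester
Product: 6 3-geranyl-4,5-bis(methoxymethoxy)benzaldehyde
Conditions: PdCl2(IPent)(3-chloropyridine) (2 mol %; IPent = 1,3-bis[2,6-di(pentan-3-yl)phenyl]imidazol-2-ylidene), KOH (aq), THF, 65 °C
Reagents that add atoms: none
Why: Suzuki–Miyaura coupling of an allylic boronate, in which the bulky carbene ligand should force reductive elimination from the σ-allyl bound at its unsubstituted terminus, so that the linear (E)-geranyl arene forms and not the branched isomer.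

Step 4
Reactants: 6 3-geranyl-4,5-bis(methoxymethoxy)benzaldehyde; 7 tert-butyl dichloroacetate
Product: 9 tert-butyl 3-chloro-3-[3-geranyl-4,5-bis(methoxymethoxy)phenyl]-2-oxopropanoate (racemic), via α-chloroglycidic ester 8 (not isolated)
Conditions: potassium tert-butoxide (1.05 equiv), THF, −40 to 0 °C; aqueous work-up; toluene, 40 °C; crude 9 used directly
Reagents that add atoms: none
Why: Darzens condensation of a dichloroacetate gives the α-chloro epoxide 8, whose benzylic C–O bond ionises easily (para-alkoxyaryl group) so that chloride shifts to the benzylic carbon and the β-chloro-α-keto ester results.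

Step 5
Reactants: 9 tert-butyl 3-chloro-3-[3-geranyl-4,5-bis(methoxymethoxy)phenyl]-2-oxopropanoate; 2 2-hydroxy-4,6-bis(methoxymethoxy)benzaldehyde
Product: 10 tert-butyl 3-[3-geranyl-4,5-bis(methoxymethoxy)phenyl]-3-[2-formyl-3,5-bis(methoxymethoxy)phenoxy]-2-oxopropanoate (racemic)
Conditions: K2CO3 (1.1 equiv), acetone, 0 °C to rt
Reagents that add atoms: none
Why: Williamson O-alkylation in which the acidic phenoxide of 2 displaces the doubly activated (benzylic and α-keto) chloride, creating the O1–C2 bond; mild base and low temperature should disfavour aldol closure onto the aldehyde, and the racemic C2 centre is corrected in step 6.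

Step 6
Reactants: 10 tert-butyl 3-[3-geranyl-4,5-bis(methoxymethoxy)phenyl]-3-[2-formyl-3,5-bis(methoxymethoxy)phenoxy]-2-oxopropanoate
Product: 12 tert-butyl (2R,3R)-2-[3-geranyl-4,5-bis(methoxymethoxy)phenyl]-3-hydroxy-5,7-bis(methoxymethoxy)-4-oxochromane-3-carboxylate, via enol tautomer 11 (not isolated)
Conditions: (5aR,10bS)-2-(pentafluorophenyl)-5a,10b-dihydro-4H,6H-indeno[2,1-b][1,2,4]triazolo[4,3-d][1,4]oxazin-2-ium tetrafluoroborate (20 mol %), i-Pr2NEt (0.5 equiv), 4 Å molecular sieves, toluene, rt
Reagents that add atoms: none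
Why: The chiral triazolylidene adds to the only aldehyde (C4 on ring A), proton transfer gives the Breslow acyl-anion equivalent, and this attacks the C3 keto group of the α-keto ester before collapse releases the carbene and the C4 ketone. This is an intramolecular crossed benzoin (aldehyde–ketone acyloin) reaction of the type used for 3-hydroxychroman-4-ones and for dynamic kinetic resolution of β-stereogenic α-keto esters. Ring C closes in a 6-exo-trig mode by forming the C3–C4 bond. The C3 carbinol configuration is set by the catalyst-controlled face of attack, and C2 by dynamic kinetic resolution: the enantiomers of 10 interconvert through enol 11 under the amine base, and only the enantiomer that places the C2 aryl group pseudo-equatorial in the catalyst-matched, hydrogen-bonded transition state should cyclise quickly (aryl and hydroxyl pseudo-equatorial, ester pseudo-axial). Chemoselectivity is built into the substrate: the keto ester cannot become an acyl-anion donor and is the most electrophilic acceptor, the tert-butyl ester resists lactonisation, and the competing aldol of enol 11 onto the deactivated aldehyde is reversible.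

Step 7
Reactants: 12 tert-butyl (2R,3R)-2-[3-geranyl-4,5-bis(methoxymethoxy)phenyl]-3-hydroxy-5,7-bis(methoxymethoxy)-4-oxochromane-3-carboxylate
Product: 15 (2R,3R)-2-(3-geranyl-4,5-dihydroxyphenyl)-3,5,7-trihydroxychroman-4-one, via hydroxy keto acid 13 (not isolated), via enediol 14 (not isolated)
Conditions: HCl (3 M aq), MeOH, 50 °C
Reagents that add atoms: none
Why: Acid-catalysed acetal methanolysis frees the four phenols, the tert-butyl ester ionises to the acid 13, and this α-hydroxy-β-keto acid decarboxylates to enediol 14, whose C3 is protonated under equilibrating acid to the thermodynamically preferred 2,3-trans isomer while the non-enolisable C2 keeps its R configuration.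

**Compound list**

1 | 2,4,6-trihydroxybenzaldehyde | O=Cc1c(O)cc(O)cc1O | starting material
2 | 2-hydroxy-4,6-bis(methoxymethoxy)benzaldehyde | COCOc1cc(O)c(C=O)c(OCOC)c1 | intermediate
3 | 3-bromo-4,5-dihydroxybenzaldehyde | O=Cc1cc(O)c(O)c(Br)c1 | starting material
4 | 3-bromo-4,5-bis(methoxymethoxy)benzaldehyde | O=Cc1cc(OCOC)c(OCOC)c(Br)c1 | intermediate
5 | 2-[(2E)-3,7-dimethylocta-2,6-dien-1-yl]-4,4,5,5-tetramethyl-1,3,2-dioxaborolane | CC(C)=CCC/C(C)=C/CB1OC(C)(C)C(C)(C)O1 | starting material
6 | 3-geranyl-4,5-bis(methoxymethoxy)benzaldehyde | CC(C)=CCC/C(C)=C/Cc1cc(C=O)cc(OCOC)c1OCOC | intermediate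
7 | tert-butyl dichloroacetate | ClC(Cl)C(=O)OC(C)(C)C | starting material
8 | tert-butyl 2-chloro-3-[3-geranyl-4,5-bis(methoxymethoxy)phenyl]oxirane-2-carboxylate (racemic) | CC(C)=CCC/C(C)=C/Cc1cc(C2OC2(Cl)C(=O)OC(C)(C)C)cc(OCOC)c1OCOC | intermediate
9 | tert-butyl 3-chloro-3-[3-geranyl-4,5-bis(methoxymethoxy)phenyl]-2-oxopropanoate (racemic) | CC(C)=CCC/C(C)=C/Cc1cc(C(Cl)C(=O)C(=O)OC(C)(C)C)cc(OCOC)c1OCOC | intermediate
10 | tert-butyl 3-[3-geranyl-4,5-bis(methoxymethoxy)phenyl]-3-[2-formyl-3,5-bis(methoxymethoxy)phenoxy]-2-oxopropanoate (racemic) | CC(C)=CCC/C(C)=C/Cc1cc(C(Oc2cc(OCOC)cc(OCOC)c2C=O)C(=O)C(=O)OC(C)(C)C)cc(OCOC)c1OCOC | intermediate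
11 | tert-butyl 3-[3-geranyl-4,5-bis(methoxymethoxy)phenyl]-3-[2-formyl-3,5-bis(methoxymethoxy)phenoxy]-2-hydroxyprop-2-enoate (enol of 10, achiral at C2) | CC(C)=CCC/C(C)=C/Cc1cc(C(Oc2cc(OCOC)cc(OCOC)c2C=O)=C(O)C(=O)OC(C)(C)C)cc(OCOC)c1OCOC | intermediate
12 | tert-butyl (2R,3R)-2-[3-geranyl-4,5-bis(methoxymethoxy)phenyl]-3-hydroxy-5,7-bis(methoxymethoxy)-4-oxochromane-3-carboxylate | CC(C)=CCC/C(C)=C/Cc1cc([C@H]2Oc3cc(OCOC)cc(OCOC)c3C(=O)[C@]2(C(=O)OC(C)(C)C)O)cc(OCOC)c1OCOC | intermediate
13 | (2R,3R)-2-(3-geranyl-4,5-dihydroxyphenyl)-3,5,7-trihydroxy-4-oxochromane-3-carboxylic acid | CC(C)=CCC/C(C)=C/Cc1cc([C@H]2Oc3cc(O)cc(O)c3C(=O)[C@]2(C(=O)O)O)cc(O)c1O | intermediate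
14 | (2R)-2-(3-geranyl-4,5-dihydroxyphenyl)-2H-chromene-3,4,5,7-tetrol | CC(C)=CCC/C(C)=C/Cc1cc([C@H]2Oc3cc(O)cc(O)c3C(O)=C2O)cc(O)c1O | intermediate
15 | (2R,3R)-2-(3-geranyl-4,5-dihydroxyphenyl)-3,5,7-trihydroxychroman-4-one | CC(C)=CCC/C(C)=C/Cc1cc([C@H]2Oc3cc(O)cc(O)c3C(=O)[C@@H]2O)cc(O)c1O | target

**Step count.** Total: 7 steps. Longest linear sequence: 6 steps (3 → 4 → 6 → 9 → 10 → 12 → 15).

**Steps most likely to fail**

Step 6. Carbene addition to the di-ortho-substituted, electron-rich aldehyde may be slow. Enolisation of 10 may not keep pace with cyclisation, so the dynamic kinetic resolution could be incomplete and stereocontrol poor. Aldol closure of the enol onto the aldehyde may also drain material. Fallback, setting out from 10: stereocontrol is moved from catalysis to separation. Cyclisation with the achiral precatalyst 2-(pentafluorophenyl)-6,7-dihydro-5H-pyrrolo[2,1-c][1,2,4]triazol-2-ium tetrafluoroborate and i-Pr2NEt in toluene should give, through the same C3–C4 ring closure, racemic tert-butyl (2R*,3R*)-2-[3-geranyl-4,5-bis(methoxymethoxy)phenyl]-3-hydroxy-5,7-bis(methoxymethoxy)-4-oxochromane-3-carboxylate F1. Its enantiomers would be separated by preparative chromatography on a chiral stationary phase, and the (2R,3R) enantiomer rejoins the route at 12.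

Step 7. The geranyl chain ortho to a freed phenol may hydrate or cyclise under acid. Cleavage of the tert-butyl ester may lag behind acetal removal. C3 may be protonated to a mixture of epimers, and C2 may epimerise by ring opening once the para hydroxyl of ring B is free. Fallback, setting out from 12: decarboxylation is separated from phenol deprotection. Heating 12 with silica gel in toluene at reflux should expel 2-methylpropene and CO2 without touching the acetals and give (2R,3R)-2-[3-geranyl-4,5-bis(methoxymethoxy)phenyl]-3-hydroxy-5,7-bis(methoxymethoxy)chroman-4-one F2. This robust protected compound can be equilibrated to the trans isomer with catalytic Et3N if needed. Brief treatment with HCl in MeOH at rt then removes the acetals and returns to the route at 15.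

Step 4. The electron-rich benzylic chloride may ionise and solvolyse during work-up. The chloro epoxide may rearrange by ester migration in place of chloride shift, and the product may self-condense under base. Fallback, setting out from 6 and rejoining at 10 (bypassing 9): Darzens condensation of 6 with tert-butyl chloroacetate and potassium tert-butoxide in THF should give racemic tert-butyl trans-3-[3-geranyl-4,5-bis(methoxymethoxy)phenyl]oxirane-2-carboxylate F3. Opening of the epoxide at its benzylic carbon by phenol 2 (Cs2CO3, DMF, 60 °C) should give tert-butyl 3-[3-geranyl-4,5-bis(methoxymethoxy)phenyl]-3-[2-formyl-3,5-bis(methoxymethoxy)phenoxy]-2-hydroxypropanoate F4 as a diastereomer mixture. Oxidation of the secondary alcohol with Dess–Martin periodinane (NaHCO3, CH2Cl2) gives 10 without exposing the keto ester to base.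

**Further compounds**

F1 | step 6 | racemic tert-butyl (2R*,3R*)-2-[3-geranyl-4,5-bis(methoxymethoxy)phenyl]-3-hydroxy-5,7-bis(methoxymethoxy)-4-oxochromane-3-carboxylate | CC(C)=CCC/C(C)=C/Cc1cc(C2Oc3cc(OCOC)cc(OCOC)c3C(=O)C2(C(=O)OC(C)(C)C)O)cc(OCOC)c1OCOC
F2 | step 7 | (2R,3R)-2-[3-geranyl-4,5-bis(methoxymethoxy)phenyl]-3-hydroxy-5,7-bis(methoxymethoxy)chroman-4-one | CC(C)=CCC/C(C)=C/Cc1cc([C@H]2Oc3cc(OCOC)cc(OCOC)c3C(=O)[C@@H]2O)cc(OCOC)c1OCOC
F3 | step 4 | tert-butyl trans-3-[3-geranyl-4,5-bis(methoxymethoxy)phenyl]oxirane-2-carboxylate (racemic) | CC(C)=CCC/C(C)=C/Cc1cc(C2OC2C(=O)OC(C)(C)C)cc(OCOC)c1OCOC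
F4 | step 4 | tert-butyl 3-[3-geranyl-4,5-bis(methoxymethoxy)phenyl]-3-[2-formyl-3,5-bis(methoxymethoxy)phenoxy]-2-hydroxypropanoate (diastereomer mixture) | CC(C)=CCC/C(C)=C/Cc1cc(C(Oc2cc(OCOC)cc(OCOC)c2C=O)C(O)C(=O)OC(C)(C)C)cc(OCOC)c1OCOC
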